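**Plan**

The target, 6-hydroxy-7-methoxy-3-(2,4,5-trimethoxyphenyl)-4H-chromen-4-one, is achiral. Retrosynthesis first masks O6 as a benzyl ether and hydrates C2=C3 to a 3-hydroxychroman-4-one.
Enabling feature: C4 is a carbonyl carbon held between C4a of ring A and the aryl-bearing C3, and C3 is tied back to ring A through C2–O1–C8a. C3–C4 is therefore cut into an aldehyde-derived acyl anion on C4a and a tethered aryl ketone.
Further cuts: O1–C2 (phenol plus α-bromo ketone), then C4–C4a (ortho-formylation of a phenol made from O-benzylvanillin). The bromo ketone goes back to 2',4',5'-trimethoxyacetophenone.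
Forward: rings A and B are bought and joined at O1–C2. Ring C closes at C3–C4, becomes the pyranone by loss of water, and the benzyl group leaves last.
Stereochemistry: the only stereocentre of the route (C3 of the ketol) forms as a racemate and disappears on dehydration, so nothing has to be controlled.

Key step: step 5

Assumption: the ketol formed in the key step is made and carried as the racemate, because its single stereocentre is destroyed in the following step and the target is achiral.

**Route**

Step 1
Reactants: 1 4-(benzyloxy)-3-methoxybenzaldehyde (O-benzylvanillin)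
Product: 3 4-(benzyloxy)-3-methoxyphenol, via aryl formate 2 (not isolated)
Conditions: mCPBA, CH2Cl2, 0 °C to rt; aq NaHCO3 wash; then K2CO3 (cat.), MeOH, rt
Reagents that add atoms: mCPBA, OOC(=O)c1cccc(Cl)c1
Why: Baeyer–Villiger oxidation of an electron-rich benzaldehyde, in which the 4-alkoxyaryl group migrates to oxygen in preference to hydride, gives the aryl formate, and base-catalysed transesterification with methanol then frees the phenol while the benzyl and methyl ethers stay untouched.

Step 2
Reactants: 3 4-(benzyloxy)-3-methoxyphenol
Product: 4 5-(benzyloxy)-2-hydroxy-4-methoxybenzaldehyde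
Conditions: MgCl2 (anhydrous), Et3N, (CH2O)n, MeCN, reflux; then 1 M HCl
Reagents that add atoms: paraformaldehyde (as formaldehyde), C=O
Why: In the Casnati–Skattebøl ortho-formylation the magnesium phenoxide delivers coordinated formaldehyde only to an ortho carbon, the open C6 (para to OMe) is preferred over C2 wedged between OH and OMe, and a second formaldehyde takes up hydride to raise the benzylic alkoxide to the aldehyde.

Step 3
Reactants: 5 1-(2,4,5-trimethoxyphenyl)ethanone (2',4',5'-trimethoxyacetophenone)
Product: 6 2-bromo-1-(2,4,5-trimethoxyphenyl)ethanone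
Conditions: CuBr2 (2 equiv), EtOAc–CHCl3, reflux
Reagents that add atoms: CuBr2, [Cu+2].[Br-].[Br-]
Why: Heterogeneous α-bromination of an aryl methyl ketone with CuBr2 runs through the copper-bound enol and stops at the monobromide, and because no free Br2 builds up, the electron-rich ring should escape nuclear bromination and no Lewis acid is present that could cleave the ortho methyl ether.

Step 4
Reactants: 4 5-(benzyloxy)-2-hydroxy-4-methoxybenzaldehyde; 6 2-bromo-1-(2,4,5-trimethoxyphenyl)ethanone
Product: 7 5-(benzyloxy)-4-methoxy-2-[2-oxo-2-(2,4,5-trimethoxyphenyl)ethoxy]benzaldehyde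
Conditions: K2CO3 (1.1 equiv), acetone, rt, stopped as soon as 4 is consumed
Reagents that add atoms: none
Why: In this Williamson ether synthesis (SN2) the chelated 2-OH is acidic enough for K2CO3 at room temperature and the phenacyl-type bromide is very reactive, so the ether should form before enolisation of the new OCH2 group can start an aldol condensation, which the donor-substituted aldehyde and ketone slow further.

Step 5
Reactants: 7 5-(benzyloxy)-4-methoxy-2-[2-oxo-2-(2,4,5-trimethoxyphenyl)ethoxy]benzaldehyde
Product: 8 rac-6-(benzyloxy)-3-hydroxy-7-methoxy-3-(2,4,5-trimethoxyphenyl)chroman-4-one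
Conditions: 2-(pentafluorophenyl)-6,7-dihydro-5H-pyrrolo[2,1-c][1,2,4]triazol-2-ium tetrafluoroborate (15 mol %), Et3N (20 mol %), degassed THF (0.05 M), Ar, rt to 40 °C
Reagents that add atoms: none
Why: Et3N frees the triazolylidene, which adds to the formyl group of 7; proton transfer gives the Breslow enaminol, an acyl anion equivalent at the future C4, which attacks the tethered ketone carbon (future C3), and proton shift with expulsion of the carbene delivers ketol 8. The closest known reaction type is the NHC-catalysed intramolecular crossed aldehyde–ketone benzoin of 2-(2-oxo-2-arylethoxy)benzaldehydes to 3-aryl-3-hydroxychroman-4-ones. Ring C closes in a 6-exo-trig mode at the ketone C=O, along the chain C4–C4a–C8a–O1–C2–C3. The new C3 stereocentre is not controlled: the catalyst is achiral, both ketone faces are attacked alike, 8 is racemic and the centre is erased in step 6. The donor and acceptor roles are fixed by the substrate, since only the formyl group carries the C–H needed for enaminol formation, while the α-aryloxy group and the out-of-plane twist imposed by the 2-methoxy group keep the otherwise donor-rich ketone electrophilic. The closure must also outrun enolisation at C2 followed by aldol condensation onto the aldehyde (Rap–Stoermer path) and intermolecular homo-benzoin, which an acidic N-C6F5 triazolium needing only substoichiometric Et3N, high dilution and exclusion of air should secure.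

Step 6
Reactants: 8 rac-6-(benzyloxy)-3-hydroxy-7-methoxy-3-(2,4,5-trimethoxyphenyl)chroman-4-one
Product: 9 6-(benzyloxy)-7-methoxy-3-(2,4,5-trimethoxyphenyl)-4H-chromen-4-one
Conditions: p-TsOH·H2O (cat.), toluene, reflux, Dean–Stark
Reagents that add atoms: none
Why: In this acid-catalysed E1 dehydration of a tertiary benzylic alcohol the 2- and 4-methoxy groups of ring B stabilise the C3 cation despite the neighbouring carbonyl, loss of a C2 proton is driven by formation of the conjugated 4-pyranone, the C3 stereocentre disappears, and aryl benzyl and methyl ethers tolerate catalytic TsOH.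

Step 7
Reactants: 9 6-(benzyloxy)-7-methoxy-3-(2,4,5-trimethoxyphenyl)-4H-chromen-4-one
Product: 10 6-hydroxy-7-methoxy-3-(2,4,5-trimethoxyphenyl)-4H-chromen-4-one (target)
Conditions: H2 (1 atm), 10% Pd/C, EtOAc–MeOH, rt, stopped after uptake of one equivalent
Reagents that add atoms: none
Why: Catalytic hydrogenolysis of an aryl benzyl ether on Pd/C at atmospheric pressure is normally faster than saturation of the trisubstituted, vinylogous-ester C2=C3 bond of an isoflavone, so a monitored reaction should give the free 6-phenol with the four methyl ethers intact.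

**Compound list**

1 | 4-(benzyloxy)-3-methoxybenzaldehyde | COc1cc(C=O)ccc1OCc1ccccc1 | starting material
2 | 4-(benzyloxy)-3-methoxyphenyl formate | COc1cc(OC=O)ccc1OCc1ccccc1 | intermediate
3 | 4-(benzyloxy)-3-methoxyphenol | COc1cc(O)ccc1OCc1ccccc1 | intermediate
4 | 5-(benzyloxy)-2-hydroxy-4-methoxybenzaldehyde | COc1cc(O)c(C=O)cc1OCc1ccccc1 | intermediate
5 | 1-(2,4,5-trimethoxyphenyl)ethanone | CC(=O)c1cc(OC)c(OC)cc1OC | starting material
6 | 2-bromo-1-(2,4,5-trimethoxyphenyl)ethanone | O=C(CBr)c1cc(OC)c(OC)cc1OC | intermediate
7 | 5-(benzyloxy)-4-methoxy-2-[2-oxo-2-(2,4,5-trimethoxyphenyl)ethoxy]benzaldehyde | COc1cc(OCC(=O)c2cc(OC)c(OC)cc2OC)c(C=O)cc1OCc1ccccc1 | intermediate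
8 | rac-6-(benzyloxy)-3-hydroxy-7-methoxy-3-(2,4,5-trimethoxyphenyl)chroman-4-one (racemic at C3) | COc1cc2OCC(O)(c3cc(OC)c(OC)cc3OC)C(=O)c2cc1OCc1ccccc1 | intermediate
9 | 6-(benzyloxy)-7-methoxy-3-(2,4,5-trimethoxyphenyl)-4H-chromen-4-one | COc1cc2occ(-c3cc(OC)c(OC)cc3OC)c(=O)c2cc1OCc1ccccc1 | intermediate
10 | 6-hydroxy-7-methoxy-3-(2,4,5-trimethoxyphenyl)-4H-chromen-4-one | COc1cc2occ(-c3cc(OC)c(OC)cc3OC)c(=O)c2cc1O | target

**Step count**

Total step count: 7
Longest linear sequence: 6 steps (steps 1, 2, 4, 5, 6, 7)

**Steps most likely to fail**

Step 5.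
- **Risk:** Addition of the enaminol to the ortho-substituted, donor-rich ketone may be slow. Enolisation at C2 with aldol condensation, or aerial oxidation of the enaminol, could then consume the substrate.
- **Fallback:** Ring C is built by the deoxybenzoin logic instead, with C2 inserted last. The fallback sets out from phenol 3. A Hoesch reaction with (2,4,5-trimethoxyphenyl)acetonitrile (ZnCl2, HCl gas, Et2O, 0 °C) acylates C6 and should precipitate 1-[5-(benzyloxy)-2-hydroxy-4-methoxyphenyl]-2-(2,4,5-trimethoxyphenyl)ethan-1-iminium chloride F1. Hot water hydrolyses this salt to the deoxybenzoin 1-[5-(benzyloxy)-2-hydroxy-4-methoxyphenyl]-2-(2,4,5-trimethoxyphenyl)ethanone F2. Heating F2 with N,N-dimethylformamide dimethyl acetal in toluene supplies the C2 carbon and closes the pyranone, and the route is rejoined at 9.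

Step 4.
- **Risk:** The freshly formed keto aldehyde may undergo onward aldol condensation under the basic alkylation conditions (Rap–Stoermer cyclisation).
- **Fallback:** The O1–C2 bond is made by activating an alcohol rather than by using a phenoxide. The fallback sets out from bromo ketone 6. HCO2Na in aqueous EtOH at reflux displaces bromide to give 2-oxo-2-(2,4,5-trimethoxyphenyl)ethyl formate F3. This ester is hydrolysed in the same pot to 2-hydroxy-1-(2,4,5-trimethoxyphenyl)ethanone F4. A Mitsunobu reaction of F4 with salicylaldehyde 4 (PPh3, DIAD, THF, 0 °C to rt) then forms the ether in a medium with no persistent base, and the route is rejoined at 7.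

Step 7.
- **Risk:** Over-reduction may occur, that is saturation of the C2=C3 bond of the pyranone in competition with O-benzyl cleavage.
- **Fallback:** The benzyl group is removed without a reductant. The fallback sets out from 9. BCl3 with pentamethylbenzene as cation scavenger (CH2Cl2, −78 °C, then MeOH quench) cleaves the aryl benzyl ether and leaves the enone and the methyl ethers alone. It comes back directly at 10 and makes no new compound (F0).

**Further compounds**

F1 | step 5 | 1-[5-(benzyloxy)-2-hydroxy-4-methoxyphenyl]-2-(2,4,5-trimethoxyphenyl)ethan-1-iminium chloride | COc1cc(O)c(C(=[NH2+])Cc2cc(OC)c(OC)cc2OC)cc1OCc1ccccc1.[Cl-]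
F2 | step 5 | 1-[5-(benzyloxy)-2-hydroxy-4-methoxyphenyl]-2-(2,4,5-trimethoxyphenyl)ethanone | COc1cc(O)c(C(=O)Cc2cc(OC)c(OC)cc2OC)cc1OCc1ccccc1
F3 | step 4 | 2-oxo-2-(2,4,5-trimethoxyphenyl)ethyl formate | O=COCC(=O)c1cc(OC)c(OC)cc1OC
F4 | step 4 | 2-hydroxy-1-(2,4,5-trimethoxyphenyl)ethanone | OCC(=O)c1cc(OC)c(OC)cc1OC
F0 | step 7 | none | none
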